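Gentiside B is cut at the ester carbonyl carbon, the one atom that separates ring carbon C1 of the catechol ring from O1 of the C23 chain. Carbon monoxide supplies that carbon. A palladium-catalysed three-component alkoxycarbonylation forges the aryl C1–C(=O) bond and the C(=O)–O1 bond in a single operation, without ring closure or change at the remote C20 stereocentre. The precursors are 1,2-bis(benzyloxy)-3-bromobenzene, whose bromine marks the position of carbonylation, and (S)-20-methyldocosan-1-ol. The alcohol is assembled by copper-catalysed coupling of a C18 bromo alcohol with the Grignard reagent of (S)-1-bromo-2-methylbutane. Hydrogenolysis of the two benzyl ethers ends the route.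

Key step: step 5

Remark: commercial (S)-1-bromo-2-methylbutane is assumed to be of high enantiomeric purity, because the optical purity of the target can only equal that of this building block.

Step 1
Reactants: 1 octadecanedioic acid
Product: 2 octadecane-1,18-diol
Conditions: BH3·THF (3 equiv), THF, 0 °C to 40 °C; then H2O
Reagents that add atoms: none
Why: Borane reduction of carboxylic acids, in which each CO2H group forms an acyloxyborane that is reduced quickly to the borate of the primary alcohol and freed by hydrolysis on work-up, and the substrate carries no other reducible group.

Step 2
Reactants: 2 octadecane-1,18-diol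
Product: 3 18-bromooctadecan-1-ol
Conditions: 48% aq. HBr (1.2 equiv), toluene, reflux
Reagents that add atoms: hydrogen bromide, Br
Why: Acid-promoted SN2 substitution of a primary alcohol by bromide in the two-phase toluene/aqueous HBr system, where the bromo alcohol formed first stays in the organic layer with its hydroxyl group held in hydrogen-bonded aggregates and should react more slowly than the diol, so that the monobromide should dominate and differs enough in polarity from its neighbours to be separated.

Step 3
Reactants: 3 18-bromooctadecan-1-ol; 4 (S)-1-bromo-2-methylbutane
Product: 8 (S)-20-methyldocosan-1-ol, via Grignard reagent 5 (not isolated), via bromoalkoxide 6 (not isolated), via coupled alkoxide 7 (not isolated)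
Conditions: (a) 4 (2.5 equiv), Mg, THF, 40 °C; (b) 3, THF, 0 °C, 5 (1.05 equiv); then Li2CuCl4 (3 mol %), NMP (4 equiv), remaining 5 added slowly, 0 °C to rt; 1 M HCl quench
Reagents that add atoms: magnesium, [Mg] (held only in 5, 6 and 7; none of it remains in 8)
Why: Kochi-type copper-catalysed sp3–sp3 Grignard cross-coupling, in which the first equivalent of 5 acts as base and turns 3 into the inert magnesium alkoxide 6 so that no foreign alkyl group can enter, a further equivalent displaces the unhindered primary bromide through an alkylcuprate to give 7 (C1–C18 from 3, C19–C22 plus the methyl branch from 4), the acid quench frees 8, and the stereocentre, bought with 4 and lying beta to the carbon–magnesium bond, is never touched and keeps the descriptor S because the new chain takes the rank of CH2Br above ethyl, methyl and H.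

Step 4
Reactants: 9 3-bromocatechol; 10 benzyl bromide
Product: 11 1,2-bis(benzyloxy)-3-bromobenzene
Conditions: BnBr (2.3 equiv), K2CO3 (3 equiv), DMF, N2, 60 °C
Reagents that add atoms: benzyl bromide 10, BrCc1ccccc1
Why: Double Williamson ether synthesis, in which K2CO3 deprotonates both acidic phenols and the phenoxides displace bromide from the reactive benzylic halide by SN2, while the aryl bromide is inert under these metal-free conditions.

Step 5
Reactants: 11 1,2-bis(benzyloxy)-3-bromobenzene (1.3 equiv); 12 carbon monoxide; 8 (S)-20-methyldocosan-1-ol
Product: 13 (S)-20-methyldocosyl 2,3-bis(benzyloxy)benzoate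
Conditions: Pd(OAc)2 (3 mol %), Xantphos (4 mol %), CO (1 atm), Et3N (3 equiv), DMAP (20 mol %), toluene, 100 °C
Reagents that add atoms: carbon monoxide 12, [C-]#[O+]
Why: Pd(OAc)2 is reduced in situ to a zerovalent palladium–Xantphos complex that adds oxidatively to the C3–Br bond of 11; CO then inserts into the aryl–palladium bond to give a divalent acylpalladium bromide, and alcohol 8, helped by Et3N as proton acceptor and DMAP as acyl shuttle, cleaves it to ester 13 with return of the zerovalent catalyst. The closest known reaction type is the Heck-type alkoxycarbonylation of aryl bromides with primary alcohols, which runs at atmospheric CO pressure with wide-bite-angle diphosphines and accepts ortho-alkoxy substituents. No ring is closed and no stereocentre is made; C20 of 8 lies nineteen methylene groups away from the reacting O1 and passes through unchanged. Site selectivity is built into the substrate, since the carbonyl carbon can only enter at the carbon that carried bromine, so the 1,2,3-substitution pattern of commercial 9 is transferred intact. The selectivity that must be won is chemoselective: CO insertion and alcoholysis have to outrun hydrodebromination through a palladium alkoxide and beta-hydride loss, which the chelating ligand, the steady CO supply and the unhindered primary hydroxyl of 8 should secure. A small excess of the cheap bromide 11 lets the valuable alcohol 8 be consumed fully, and the benzyl ethers and the saturated chain are inert to all components.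

Step 6
Reactants: 13 (S)-20-methyldocosyl 2,3-bis(benzyloxy)benzoate
Product: 14 gentiside B
Conditions: H2 (1 atm), 10% Pd/C, EtOAc/THF, rt
Reagents that add atoms: none
Why: Heterogeneous catalytic hydrogenolysis cleaves only the two benzylic C–O bonds, whereas the ester oxygen sits on a non-benzylic primary alkyl carbon and the saturated chain with its C20 stereocentre offers nothing to reduce, so the free catechol should result under neutral conditions.

Compound list
1 | octadecanedioic acid | OC(=O)CCCCCCCCCCCCCCCCC(=O)O | starting material
2 | octadecane-1,18-diol | OCCCCCCCCCCCCCCCCCCO | intermediate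
3 | 18-bromooctadecan-1-ol | OCCCCCCCCCCCCCCCCCCBr | intermediate
4 | (S)-1-bromo-2-methylbutane | CC[C@H](C)CBr | starting material
5 | (S)-2-methylbutylmagnesium bromide | CC[C@H](C)C[Mg]Br | intermediate
6 | bromomagnesium 18-bromooctadecan-1-olate | BrCCCCCCCCCCCCCCCCCCO[Mg]Br | intermediate
7 | bromomagnesium (S)-20-methyldocosan-1-olate | CC[C@H](C)CCCCCCCCCCCCCCCCCCCO[Mg]Br | intermediate
8 | (S)-20-methyldocosan-1-ol | CC[C@H](C)CCCCCCCCCCCCCCCCCCCO | intermediate
9 | 3-bromocatechol (3-bromobenzene-1,2-diol) | Oc1cccc(Br)c1O | starting material
10 | benzyl bromide | BrCc1ccccc1 | starting material
11 | 1,2-bis(benzyloxy)-3-bromobenzene | Brc1cccc(OCc2ccccc2)c1OCc1ccccc1 | intermediate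
12 | carbon monoxide | [C-]#[O+] | starting material
13 | (S)-20-methyldocosyl 2,3-bis(benzyloxy)benzoate | CC[C@H](C)CCCCCCCCCCCCCCCCCCCOC(=O)c1cccc(OCc2ccccc2)c1OCc1ccccc1 | intermediate
14 | gentiside B, (S)-20-methyldocosyl 2,3-dihydroxybenzoate | CC[C@H](C)CCCCCCCCCCCCCCCCCCCOC(=O)c1cccc(O)c1O | target

Total step count: 6
Longest linear sequence: 5 steps (steps 1, 2, 3, 5 and 6, from 1 to 14)

Steps most likely to fail, in order: step 5, step 3, step 2.

**Step 5** carries the main risk. Oxidative addition into the electron-rich C–Br bond next to an alkoxy group may be slow. Alcoholysis of the acylpalladium by a single equivalent of a waxy alcohol may also lag, so that catalyst decay and hydrodebromination compete. The fallback sets out from 11 and comes back at 13. It brings in the carbonyl carbon as CO2 through a main-group organometallic instead of a palladium cycle. Bromine–lithium exchange of 11 with n-BuLi in THF at −78 °C is faster than any attack on the benzyl ethers and gives [2,3-bis(benzyloxy)phenyl]lithium F1. Dry CO2 followed by dilute HCl converts this into 2,3-bis(benzyloxy)benzoic acid F2. Steglich esterification of F2 with alcohol 8 (DCC, DMAP, CH2Cl2, rt) then delivers 13.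

**Step 3** comes next. Aggregation or precipitation of the long-chain magnesium alkoxide may stall the substitution. The Grignard reagent would then be lost to homocoupling, and the C–Br bond to halogen–metal exchange and reduction. The fallback sets out from 3 and comes back at 8, and it couples a neutral, fully soluble electrophile. TBSCl and imidazole in CH2Cl2/DMF convert 3 into tert-butyl[(18-bromooctadecyl)oxy]dimethylsilane F3. Li2CuCl4-catalysed coupling with 1.3 equiv of 5 in THF gives tert-butyldimethyl{[(S)-20-methyldocosyl]oxy}silane F4. Treatment with 1 M aqueous HCl in THF at 40 °C removes the silyl group to give 8.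

**Step 2** is third. The two termini of 2 are equivalent, so substitution may run on to the second hydroxyl group or stop early. Acid-promoted ether formation between chains may erode the material balance further. The fallback sets out from 2 and comes back at 8, and it differentiates the ends by mono-protection before any bromide is introduced. One equivalent of NaH in warm THF should precipitate sodium 18-hydroxyoctadecan-1-olate F5. TBSCl silylates this faster than protons are exchanged and gives 18-[(tert-butyldimethylsilyl)oxy]octadecan-1-ol F6. A neutral Appel reaction (CBr4, PPh3, CH2Cl2, 0 °C) converts the remaining hydroxyl group into bromide and so gives F3. This continues through F4 to 8 as described for step 3.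

Further compounds
F1 | step 5 | [2,3-bis(benzyloxy)phenyl]lithium | [Li]c1cccc(OCc2ccccc2)c1OCc1ccccc1
F2 | step 5 | 2,3-bis(benzyloxy)benzoic acid | OC(=O)c1cccc(OCc2ccccc2)c1OCc1ccccc1
F3 | step 3 | tert-butyl[(18-bromooctadecyl)oxy]dimethylsilane | CC(C)(C)[Si](C)(C)OCCCCCCCCCCCCCCCCCCBr
F4 | step 3 | tert-butyldimethyl{[(S)-20-methyldocosyl]oxy}silane | CC[C@H](C)CCCCCCCCCCCCCCCCCCCO[Si](C)(C)C(C)(C)C
F5 | step 2 | sodium 18-hydroxyoctadecan-1-olate | [Na+].[O-]CCCCCCCCCCCCCCCCCCO
F6 | step 2 | 18-[(tert-butyldimethylsilyl)oxy]octadecan-1-ol | CC(C)(C)[Si](C)(C)OCCCCCCCCCCCCCCCCCCO
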